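**Retrosynthetic overview**

1. The only ring, the butenolide, is not built. It is bought as 3‑methyltetronic acid (1) and only activated, as enol triflate 2.
2. The C16 side chain is hexadeca‑1,15‑diene (3). Its mono‑9‑BBN adduct 4 is joined to 2 at ring carbon 4 (sp2–sp3 Suzuki disconnection), giving terminal alkene 5.
3. Key disconnection: the secondary C–O bond at chain carbon 2 of target 6, i.e. 6 ⇒ 5 + AcOH. The acetate and the (S) centre are installed together, last, by a catalytic enantioselective Markovnikov hydroacetoxylation of the terminal alkene.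
4. Order: 1 → 2; 3 → 4; 2 + 4 → 5; 5 → 6. Three steps, no protecting groups.

Assumption: 1 and 3 are taken as catalogue compounds. The (R,R) enantiomer of the new catalyst is taken to give the (S) acetate; this is checked on a small sample of 5 by chiral HPLC, and the mirror‑image catalyst is used if the sense is opposite.

Catalyst used in step 3: Co(L1), C58H80CoN2O2, the divalent cobalt complex of L1. L1 is the dianion of (1R,2R)‑N,N'‑bis[5‑tert‑butyl‑3‑(2,4,6‑triisopropylphenyl)salicylidene]cyclohexane‑1,2‑diamine. It is made from the salen ligand and Co(OAc)2.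

**Route**

Step 1
Reactants: 1 4‑hydroxy‑3‑methylfuran‑2(5H)‑one (3‑methyltetronic acid)
Product: 2 4‑methyl‑5‑oxo‑2,5‑dihydrofuran‑3‑yl trifluoromethanesulfonate
Conditions: Tf2O (1.1 equiv), iPr2NEt (1.2 equiv), CH2Cl2, −78 °C to 0 °C, 1 h
Reagents that add atoms: trifluoromethanesulfonic anhydride (Tf2O), O=S(=O)(OS(=O)(=O)C(F)(F)F)C(F)(F)F
Why: O‑sulfonylation of a vinylogous acid (enol triflate formation); the acidic enol OH reacts on oxygen with Tf2O and a hindered amine at low temperature, and no stereocentre is involved.

Step 2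
Reactants: 3 hexadeca‑1,15‑diene (4 equiv); 2 4‑methyl‑5‑oxo‑2,5‑dihydrofuran‑3‑yl trifluoromethanesulfonate (1 equiv)
Product: 5 4‑(hexadec‑15‑en‑1‑yl)‑3‑methylfuran‑2(5H)‑one, via 9‑(hexadec‑15‑en‑1‑yl)‑9‑BBN 4 (not isolated)
Conditions: 9‑BBN (1.3 equiv), THF, 0 °C to rt, 3 h; then 2, Pd(dppf)Cl2 (5 mol%), aq. K3PO4 (3 M, 3 equiv), DMF, rt to 45 °C, 12 h
Reagents that add atoms: none
Why: Anti‑Markovnikov hydroboration followed by B‑alkyl Suzuki–Miyaura coupling; the excess diene puts about five sixths of the boron into the mono adduct and consumes all B–H, and the electron‑poor enol triflate adds to zerovalent palladium and couples at ring carbon 4 while the second terminal alkene and the lactone stay untouched (no stereocentre formed).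

Step 3
Reactants: 5 4‑(hexadec‑15‑en‑1‑yl)‑3‑methylfuran‑2(5H)‑one
Product: 6 (2S)‑16‑(4‑methyl‑5‑oxo‑2,5‑dihydrofuran‑3‑yl)hexadecan‑2‑yl acetate
Conditions: (R,R)‑Co(L1) (5 mol%), AcOH (10 equiv), N‑fluoro‑2,4,6‑trimethylpyridinium triflate (2 equiv), PhSiH3 (2 equiv), PhCF3, −20 °C to 0 °C, 16 h, Ar
Reagents that add atoms: acetic acid, CC(=O)O
Why: Proposed new method: enantioselective intermolecular Markovnikov hydroacetoxylation of an unactivated α‑olefin by metal‑hydride hydrogen‑atom transfer and radical–polar crossover with the new pocket‑type catalyst Co(L1); a trivalent cobalt hydride (from Co(L1), the N–F oxidant and PhSiH3) gives a hydrogen atom to the terminal CH2, the secondary radical is caught by cobalt and oxidised to a tetravalent sec‑alkylcobalt species whose two diastereomers interconvert by Co–C homolysis, and acetic acid displaces cobalt from carbon with inversion, faster from the diastereomer in which the methyl group lies against a triisopropylphenyl wall and the long chain leaves through the open quadrant, which sets chain carbon 2 as (S); the tetrasubstituted, electron‑poor butenolide alkene is not a competent hydrogen‑atom acceptor and the lactone is inert to the silane at 0 °C; the closest known reaction types are the racemic cobalt‑salen/silane/N‑fluoropyridinium Markovnikov hydroalkoxylation and hydroacyloxylation of terminal alkenes (Mukaiyama‑type hydrofunctionalization) and the enantioselective ring‑closing version that turns terminal alkenols into 2‑methyltetrahydrofurans, where a chiral cobalt salen already makes the same CH3 against CH2R choice; new here are enantiocontrol without a tether and acetic acid as external nucleophile.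

**Compound list**

1 | 4‑hydroxy‑3‑methylfuran‑2(5H)‑one (3‑methyltetronic acid) | CC1=C(O)COC1=O | starting material
2 | 4‑methyl‑5‑oxo‑2,5‑dihydrofuran‑3‑yl trifluoromethanesulfonate | CC1=C(OS(=O)(=O)C(F)(F)F)COC1=O | intermediate
3 | hexadeca‑1,15‑diene | C=CCCCCCCCCCCCCCC=C | starting material
4 | 9‑(hexadec‑15‑en‑1‑yl)‑9‑borabicyclo[3.3.1]nonane | C=CCCCCCCCCCCCCCCB1C2CCCC1CCC2 | intermediate
5 | 4‑(hexadec‑15‑en‑1‑yl)‑3‑methylfuran‑2(5H)‑one | C=CCCCCCCCCCCCCCCC1=C(C)C(=O)OC1 | intermediate
6 | (2S)‑16‑(4‑methyl‑5‑oxo‑2,5‑dihydrofuran‑3‑yl)hexadecan‑2‑yl acetate | CC(=O)O[C@@H](C)CCCCCCCCCCCCCCC1=C(C)C(=O)OC1 | target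

**Step count and risks**

Total steps: 3. Longest linear sequence: 3 (1 → 2 → 5 → 6).

Steps most likely to fail, in order of risk:

Step 3 (the new reaction). The main risk is low enantioselectivity, because methyl and n‑alkyl must be told apart without a tether. Lesser risks are alkene isomerisation along the chain and simple reduction to the alkane. The fallback uses known chemistry, sets out from 5 and comes back at 6. A Tsuji–Wacker oxidation (PdCl2 10 mol%, CuCl 1 equiv, O2, DMF/H2O 7:1, rt) gives the methyl ketone 3‑methyl‑4‑(15‑oxohexadecyl)furan‑2(5H)‑one F1. A Prelog‑selective alcohol dehydrogenase (ADH‑A from Rhodococcus ruber or an (S)‑selective ketoreductase, NADH, iPrOH as hydride donor, phosphate buffer pH 7, 30 °C) reduces F1 to 4‑[(15S)‑15‑hydroxyhexadecyl]‑3‑methylfuran‑2(5H)‑one F2; such enzymes typically give methyl carbinols in very high ee. Acetylation (Ac2O, pyridine, DMAP cat., CH2Cl2, 0 °C to rt) proceeds with retention and returns to 6.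

Step 2. The risks are hydrolysis of the triflate or lactone by the aqueous base, and bis‑coupled material from the doubly hydroborated diene. The fallback is a base‑free Negishi coupling; it sets out from 2 and comes back at 5. The chain is made separately: bought 1,12‑dibromododecane F3 (3 equiv) is coupled with bought but‑3‑en‑1‑ylmagnesium bromide F4 (Li2CuCl4 3 mol%, THF, −10 °C to rt) to give 16‑bromohexadec‑1‑ene F5. Zinc insertion (Zn dust, LiCl, THF, 50 °C) gives hexadec‑15‑en‑1‑ylzinc bromide F6, which couples with 2 (Pd(dppf)Cl2 3 mol%, THF, rt) to give 5.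

Step 1. The risk is that the triflate is too labile to isolate and store (it reverts to 1 with moisture or nucleophiles). The fallback replaces the sulfonate by a halide; it sets out from 1 and comes back at 5. Deoxybromination of 1 (oxalyl bromide 1.2 equiv, DMF cat., CH2Cl2, 0 °C to rt) gives the stable 4‑bromo‑3‑methylfuran‑2(5H)‑one F7. F7 is coupled with borane 4 under the step 2 conditions (Pd(dppf)Cl2, aq. K3PO4, THF/DMF, 45 °C) to give 5.

**Further compounds**

F1 | step 3 | 3‑methyl‑4‑(15‑oxohexadecyl)furan‑2(5H)‑one | CC(=O)CCCCCCCCCCCCCCC1=C(C)C(=O)OC1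
F2 | step 3 | 4‑[(15S)‑15‑hydroxyhexadecyl]‑3‑methylfuran‑2(5H)‑one | C[C@H](O)CCCCCCCCCCCCCCC1=C(C)C(=O)OC1
F3 | step 2 | 1,12‑dibromododecane (bought) | BrCCCCCCCCCCCCBr
F4 | step 2 | but‑3‑en‑1‑ylmagnesium bromide (bought) | C=CCC[Mg]Br
F5 | step 2 | 16‑bromohexadec‑1‑ene | C=CCCCCCCCCCCCCCCBr
F6 | step 2 | hexadec‑15‑en‑1‑ylzinc bromide | C=CCCCCCCCCCCCCCC[Zn]Br
F7 | step 1 | 4‑bromo‑3‑methylfuran‑2(5H)‑one | CC1=C(Br)COC1=O
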